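## Structural features

Neocryptomerin is built from two flavone (2-aryl-4H-chromen-4-one) units, each with rings A, B and C. A single diaryl ether oxygen joins C4' of ring B of unit 1 to C6'' of ring A of unit 2. Unit 1 carries a hydroxyl on C5 and the only methyl ether on C7; unit 2 carries hydroxyls on C5'', C7'' and C4''' and the ether oxygen on C6''. The molecule is flat and has no stereocentre, so no stereocentres stand next to each other and every problem is one of regiochemistry and of telling five oxygen functions apart. The fragile points are the free phenols (oxidation), both pyranone rings (opened by hot strong base), the polyoxygenated ring A of unit 2 (it can open and re-close under acid to the 8-aryloxy isomer) and the single methyl ether, which must outlive every deprotection. The real difficulty lies in ring A of unit 2: its ether oxygen sits between two oxygenated carbons, so the diaryl ether would have to be forged on a doubly flanked phenol, and a ring with two hydroxyls ortho to the acyl group can close ring C in two directions. The key step uses the fact that the C5–O and C5''–O bonds each lie peri to a C4 carbonyl oxygen of ring C, so both oxygens can be added last by carbonyl-directed C–H oxygenation. Without them, ring A of unit 1 is the ring of a purchasable methoxy ketone, and ring A of unit 2 keeps one ortho hydroxyl and an ether oxygen with a single ortho neighbour.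

## Logic of the disconnections

18 ⇒ 17. The two acyl–oxygen bonds of the esters on O7'' and O4''' are cut. These phenols must be electron-poor esters while the rings are oxidised. The forward step must remove both esters without touching the methyl ether or opening either pyranone.

17 ⇒ 15. The C5–O and C5''–O bonds are cut, both peri to a C4 carbonyl. This removes the hydroxyl-differentiation problem in unit 1, the doubly flanked ether and the two-way ring closure in unit 2. The forward step must oxygenate two C–H bonds site-selectively in one molecule that also holds a diaryl ether, a methyl ether and two esters.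

15 ⇒ 14 ⇒ 13. The two pivaloyl–oxygen bonds and then the two benzyl–oxygen bonds are exchanged. Esters would not survive the basic C–C bond formations, and benzyl ethers would not survive hot acid and the iodine oxidant. The forward steps must cleave the benzyl ethers without reducing either C2=C3 bond.

13 ⇒ 12 ⇒ 11. O1–C2 of unit 1 (ring closure with loss of water) and then C2–C3 of unit 1 (acyl shift from oxygen to carbon) are cut. Unit 1 falls back to an aryl ester. The forward step needs a base that enolises the methyl ketone yet leaves the pyranone of unit 2 closed.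

11 ⇒ 9 + 10. The ester C–O bond is cut. This splits the molecule into the complete unit 2 acid and the purchased ketone 10, which already holds the methyl ether. The forward step must acylate a hydrogen-bonded phenol.

9 ⇒ 8. O1''–C2'' is cut. Ring C of unit 2 opens to a chalcone with a single ortho hydroxyl, so closure is unambiguous. The forward step is an oxidative cyclisation that tolerates a free carboxylic acid and benzyl ethers.

8 ⇒ 7 ⇒ 5 + 6. The C2''=C3'' bond is cut (carbonyl condensation), and the carboxylic acid is traced to its methyl ester. The aldehyde 6 is purchased. The forward step must condense a methyl ketone that also carries a phenoxide and a carboxylate.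

5 ⇒ 3 + 4. The bond between the ether oxygen and C4' of ring B of unit 1 is cut. Ring B is activated by its para ester for addition–elimination, and the phenol oxygen has only one ortho substituent. The forward step must choose the free 5'-hydroxyl over the chelated 2'-hydroxyl.

3 ⇒ 1. The C5'–O bond (the future C6''–O) is cut, para to the phenol oxygen. Compound 1 is purchased. The forward step is a para-selective phenol hydroxylation.

## Other disconnections considered

Alternative 1: The cut runs through ring A of unit 2 (C7''–C8'' and C4a''–C8a''), which is built by a Danheiser benzannulation. Heating cyclobutenone A1 with silyloxyalkyne A2 should open A1 to a vinylketene, add the alkyne by [2+2], open the new four-membered ring and close six electrons to phenol A3.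
- In its favour: the aryloxy group is already on the four-carbon piece, so no hindered diaryl ether has to be made. All four oxygens of the ring come out differentiated (free hydroxyl for O7'', isopropyl on O5'', silyl on the future O1''), so ring C can later close only one way.
- Against it here: A1 and A2 are sensitive and each needs several steps. After A3 the crowded carbon between the isopropoxy and silyloxy groups must still be acylated, ring C built and the aryl bromide converted into unit 1. An isopropyl ether must finally be cleaved beside the methyl ether.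
- Comparison: on structure it is the equal of the chosen plan in avoiding both classical problems. It is the better plan in one respect: the 5''-oxygen is present from the start, so nothing has to be oxidised beside the aryloxy group. On mechanism, a pericyclic cascade with regiochemistry fixed by ketene–alkyne polarity is as predictable as chelation-directed metalation and does not depend on catalyst turnover at a hindered site. On step economy it is clearly longer and uses none of the purchasable flavonoid building blocks.

Alternative 2: The cut removes ring C of unit 1 (O1–C8a, C4–C4a and O1–C2). Fluoride-triggered elimination of silyl triflate A4 should release an aryne. The carboxylate of propiolic acid A5 adds at the aryne carbon remote from the methoxy group, the aryl anion attacks the carboxyl carbon (net insertion into the C–O bond), and the phenoxide then adds to the ynone to give A6.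
- In its favour: it is a highly convergent late coupling, the 5-oxygen of unit 1 is present from the start, and regiochemistry follows from the distortion of the alkoxy aryne.
- Against it here: A5 already contains the whole of unit 2 with its doubly flanked ether, so the hard problems are only moved upstream. Arylpropiolic acids lose CO2 easily, simple O-arylation and five-membered ring closure compete, and the end game must cleave the 5-O-methyl but not the 7-O-methyl ether.
- Comparison: for unit 1 it is the equal or the better of the chosen plan, because no C–H bond is oxidised there. For unit 2 it is worse, because the chosen plan removes the flanked-ether problem and this one does not. Mechanistically both steps are predictable polar processes. In step economy the key step is as short, but the total is longer because A4 and A5 are both multi-step.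

Alternative 3: The cut is O1''–C8a'', an aryl C–H bond turned into C–O while ring C of unit 2 closes. Anodic oxidation of diketone A7 in a fluorinated alcohol should join the enol oxygen to the free ortho carbon of the trioxygenated ring, with loss of two electrons and two protons, to give A8.
- In its favour: the ring has a single free ortho position, so closure is unambiguous. The 5''-oxygen is present from the start, and no metal or chemical oxidant is consumed.
- Against it here: the ether oxygen is the middle one of three adjacent oxygens, so the flanked diaryl ether remains. The anode must choose the arene over the active methylene and over the other alkoxy ring. The carbon to be attacked is ortho to the acyl group, and the closure has no close precedent for chromones. Two methyl ethers must finally be distinguished.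
- Comparison: both plans oxidise a ring A C–H bond late. The chosen plan relies on inner-sphere chelation control on a substrate class where this has been done; the alternative relies on innate electronics. The alternative is the better on reagent economy and in carrying the 5''-oxygen from the start. The step counts are about equal.

Key step: step 9

Remark: locants are unprimed and single-primed for unit 1 (the 7-methoxyflavone) and double- and triple-primed for unit 2; primed locants of acetophenones refer to their benzene ring.
Remark: the structures of precursor 15 and product 17 were re-derived from the target and need no correction.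
Remark: the dipivalate precursor is kept; its preparation is shortened by buying 1 (one step from 2',4'-dihydroxyacetophenone if needed), by hydrolysing the ester in the condensation flask, and by not isolating 12.

## Route

Step 1
Reactants: 1 4'-benzyloxy-2'-hydroxyacetophenone
Product: 3 4'-benzyloxy-2',5'-dihydroxyacetophenone, via aryl sulfate potassium salt 2 (not isolated)
Conditions: K2S2O8, aq. NaOH, pyridine, 0 °C → rt; then aq. HCl, 80 °C
Reagents that add atoms: potassium peroxodisulfate, [K+].[K+].[O-]S(=O)(=O)OOS(=O)(=O)[O-]
Why: Elbs persulfate oxidation: the phenoxide of 1 attacks a peroxide oxygen through C5', the only free carbon para to the 2'-oxygen, and acid hydrolyses the aryl sulfate 2. The benzyl ether and acetyl group tolerate cold alkaline persulfate and brief warm dilute acid, and unreacted 1 can be extracted before the hydrolysis.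

Step 2
Reactants: 3 4'-benzyloxy-2',5'-dihydroxyacetophenone; 4 methyl 4-fluorobenzoate
Product: 5 methyl 4-[5-acetyl-2-(benzyloxy)-4-hydroxyphenoxy]benzoate
Conditions: Cs2CO3, DMSO, 100 °C, argon
Reagents that add atoms: none
Why: Nucleophilic aromatic substitution (addition–elimination) on the fluoroarene activated by its para ester. The 2'-hydroxyl is held in a hydrogen bond to the acetyl group and conjugated with it, so the 5'-phenoxide, which has one ortho substituent, is the nucleophile; argon protects the hydroquinone.

Step 3
Reactants: 5 methyl 4-[5-acetyl-2-(benzyloxy)-4-hydroxyphenoxy]benzoate; 6 4-(benzyloxy)benzaldehyde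
Product: 8 4-[2-(benzyloxy)-5-{(2E)-3-[4-(benzyloxy)phenyl]prop-2-enoyl}-4-hydroxyphenoxy]benzoic acid, via acetophenone carboxylic acid 7 (not isolated)
Conditions: KOH, EtOH–H2O, 50 °C; then 6, rt; aq. HCl
Reagents that add atoms: potassium hydroxide, [K+].[OH-]
Why: Ester saponification followed by Claisen–Schmidt condensation: the methyl ketone enolate adds to the non-enolisable aldehyde and E1cB loss of water gives the enone, E by thermodynamic control. Hydrolysing first removes the ester as a competing electrophile and delivers the acid needed in step 5.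

Step 4
Reactants: 8 4-[2-(benzyloxy)-5-{(2E)-3-[4-(benzyloxy)phenyl]prop-2-enoyl}-4-hydroxyphenoxy]benzoic acid
Product: 9 4-({7-(benzyloxy)-2-[4-(benzyloxy)phenyl]-4-oxo-4H-chromen-6-yl}oxy)benzoic acid
Conditions: I2 (10 mol%), DMSO, 130 °C
Reagents that add atoms: none
Why: Iodine-catalysed oxidative cyclisation of a 2'-hydroxychalcone: oxa-Michael closure to the flavanone, α-iodination and loss of HI, with DMSO returning HI to I2. The ring has a single ortho hydroxyl, so ring C of unit 2 can close in one direction only.

Step 5
Reactants: 9 4-({7-(benzyloxy)-2-[4-(benzyloxy)phenyl]-4-oxo-4H-chromen-6-yl}oxy)benzoic acid; 10 2'-hydroxy-4'-methoxyacetophenone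
Product: 11 2-acetyl-5-methoxyphenyl 4-({7-(benzyloxy)-2-[4-(benzyloxy)phenyl]-4-oxo-4H-chromen-6-yl}oxy)benzoate
Conditions: EDC·HCl, DMAP, CH2Cl2–DMF, rt
Reagents that add atoms: none
Why: Steglich esterification: the carbodiimide activates the acid and DMAP relays the acyl group as an N-acylpyridinium ion, reactive enough for the hydrogen-bonded phenol of 10. No other nucleophile is present.

Step 6
Reactants: 11 2-acetyl-5-methoxyphenyl 4-({7-(benzyloxy)-2-[4-(benzyloxy)phenyl]-4-oxo-4H-chromen-6-yl}oxy)benzoate
Product: 13 7''-O,4'''-O-dibenzyl-5,5''-dideoxyneocryptomerin, via 1,3-diketone 12 (not isolated)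
Conditions: LiN(SiMe3)2 (3 equiv), THF, −78 °C → rt; aq. HCl; crude, p-TsOH·H2O (cat.), toluene, 100 °C
Reagents that add atoms: none
Why: Baker–Venkataraman rearrangement: the lithium enolate of the methyl ketone attacks the neighbouring aroyl ester through a six-membered transition state, moving the acyl group from oxygen to carbon; acid then closes ring C of unit 1 by addition of the phenol to the distal carbonyl and loss of water. A non-nucleophilic amide base at low temperature spares the pyranone of unit 2 and the benzyl ethers.

Step 7
Reactants: 13 7''-O,4'''-O-dibenzyl-5,5''-dideoxyneocryptomerin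
Product: 14 5,5''-dideoxyneocryptomerin
Conditions: H2 (1 atm), 10% Pd/C, THF–MeOH, rt
Reagents that add atoms: none
Why: Hydrogenolysis of the two benzyl aryl ethers. The C2=C3 bonds are vinylogous-ester alkenes that should not be reduced at one atmosphere and room temperature, and the diaryl and methyl ethers are inert.

Step 8
Reactants: 14 5,5''-dideoxyneocryptomerin
Product: 15 5,5''-dideoxyneocryptomerin 7'',4'''-dipivalate
Conditions: PivCl, Et3N, DMAP (cat.), CH2Cl2, 0 °C → rt
Reagents that add atoms: pivaloyl chloride, CC(C)(C)C(=O)Cl
Why: DMAP-catalysed O-acylation of the two phenols, the only nucleophiles in 14. Pivalates resist hot CF3CO2H, deactivate their rings towards the iodine oxidant and are weak, hindered donors towards ruthenium.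

Step 9
Reactants: 15 5,5''-dideoxyneocryptomerin 7'',4'''-dipivalate
Product: 17 neocryptomerin 7'',4'''-dipivalate, via 5,5''-bis(trifluoroacetate) 16 (not isolated)
Conditions: [RuCl2(p-cymene)]2 (5 mol% + 5 mol%), PhI(O2CCF3)2 (5 equiv, in portions), CF3CO2H–(CF3CO)2O 3:1, 80 °C; evaporate; THF–H2O, rt
Reagents that add atoms: [bis(trifluoroacetoxy)iodo]benzene, O=C(OI(OC(=O)C(F)(F)F)c1ccccc1)C(F)(F)F (one trifluoroacetate oxygen per new C–O bond; its ligands exchange with the solvent acid, trifluoroacetic acid, OC(=O)C(F)(F)F)
Why: Chloride–trifluoroacetate exchange gives a divalent ruthenium carboxylate that binds each C4 carbonyl oxygen, and carboxylate-assisted deprotonation metalates the peri C5–H (and C5''–H) to a five-membered ruthenacycle (Ru–O=C4–C4a–C5). The iodine reagent oxidises the metallacycle to tetravalent ruthenium, and C–O reductive elimination releases the aryl trifluoroacetate and divalent ruthenium. The closest known reaction is the ruthenium-catalysed ketone-directed ortho C–H hydroxylation already applied to C5 of simple flavones and chromones, here run twice in one molecule. No ring closes and no stereocentre forms. The selectivity needed is for C5–H and C5''–H over every other aromatic C–H, and geometry secures it: only the peri hydrogens reach a carbonyl-bound metal, C3–H would need a four-membered ring, and the pivalate carbonyls are weaker and hindered donors. Oxidation of the rings by the iodine reagent is held back by the acylated phenols, the electron-poor chromone cores and the acidic medium, while (CF3CO)2O keeps each new phenol capped as in 16 so that it neither chelates the catalyst nor is oxidised further. C5–H of unit 1 should react first and C5''–H, flanked by the aryloxy group, more slowly, hence the excess oxidant in portions and the second catalyst charge. Wet THF then hydrolyses only the two activated trifluoroacetates and leaves the pivalates.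

Step 10
Reactants: 17 neocryptomerin 7'',4'''-dipivalate
Product: 18 neocryptomerin
Conditions: K2CO3, MeOH–THF, rt; then dilute HCl
Reagents that add atoms: none
Why: Base-mediated methanolysis (transesterification) of the two aryl pivalates. The methyl ether, the diaryl ether and both pyranones are stable to K2CO3 in methanol at room temperature, and the chelated 5-hydroxyls are only deprotonated and return on acidification.

## Compound list

1 | 4'-benzyloxy-2'-hydroxyacetophenone | CC(=O)c1ccc(OCc2ccccc2)cc1O | starting material
2 | potassium 5-acetyl-2-(benzyloxy)-4-hydroxyphenyl sulfate | CC(=O)c1cc(OS(=O)(=O)[O-])c(OCc2ccccc2)cc1O.[K+] | intermediate (not isolated)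
3 | 4'-benzyloxy-2',5'-dihydroxyacetophenone | CC(=O)c1cc(O)c(OCc2ccccc2)cc1O | intermediate
4 | methyl 4-fluorobenzoate | COC(=O)c1ccc(F)cc1 | starting material
5 | methyl 4-[5-acetyl-2-(benzyloxy)-4-hydroxyphenoxy]benzoate | COC(=O)c1ccc(Oc2cc(C(C)=O)c(O)cc2OCc2ccccc2)cc1 | intermediate
6 | 4-(benzyloxy)benzaldehyde | O=Cc1ccc(OCc2ccccc2)cc1 | starting material
7 | 4-[5-acetyl-2-(benzyloxy)-4-hydroxyphenoxy]benzoic acid (present as its potassium salt) | OC(=O)c1ccc(Oc2cc(C(C)=O)c(O)cc2OCc2ccccc2)cc1 | intermediate (not isolated)
8 | 4-[2-(benzyloxy)-5-{(2E)-3-[4-(benzyloxy)phenyl]prop-2-enoyl}-4-hydroxyphenoxy]benzoic acid | OC(=O)c1ccc(Oc2cc(C(=O)/C=C/c3ccc(OCc4ccccc4)cc3)c(O)cc2OCc2ccccc2)cc1 | intermediate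
9 | 4-({7-(benzyloxy)-2-[4-(benzyloxy)phenyl]-4-oxo-4H-chromen-6-yl}oxy)benzoic acid | OC(=O)c1ccc(Oc2cc3c(=O)cc(-c4ccc(OCc5ccccc5)cc4)oc3cc2OCc2ccccc2)cc1 | intermediate
10 | 2'-hydroxy-4'-methoxyacetophenone | CC(=O)c1ccc(OC)cc1O | starting material
11 | 2-acetyl-5-methoxyphenyl 4-({7-(benzyloxy)-2-[4-(benzyloxy)phenyl]-4-oxo-4H-chromen-6-yl}oxy)benzoate | CC(=O)c1ccc(OC)cc1OC(=O)c1ccc(Oc2cc3c(=O)cc(-c4ccc(OCc5ccccc5)cc4)oc3cc2OCc2ccccc2)cc1 | intermediate
12 | 1-(2-hydroxy-4-methoxyphenyl)-3-[4-({7-(benzyloxy)-2-[4-(benzyloxy)phenyl]-4-oxo-4H-chromen-6-yl}oxy)phenyl]propane-1,3-dione | COc1ccc(C(=O)CC(=O)c2ccc(Oc3cc4c(=O)cc(-c5ccc(OCc6ccccc6)cc5)oc4cc3OCc3ccccc3)cc2)c(O)c1 | intermediate (not isolated)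
13 | 7''-O,4'''-O-dibenzyl-5,5''-dideoxyneocryptomerin; 7-(benzyloxy)-2-[4-(benzyloxy)phenyl]-6-[4-(7-methoxy-4-oxo-4H-chromen-2-yl)phenoxy]-4H-chromen-4-one | COc1ccc2c(=O)cc(-c3ccc(Oc4cc5c(=O)cc(-c6ccc(OCc7ccccc7)cc6)oc5cc4OCc4ccccc4)cc3)oc2c1 | intermediate
14 | 5,5''-dideoxyneocryptomerin; 7-hydroxy-2-(4-hydroxyphenyl)-6-[4-(7-methoxy-4-oxo-4H-chromen-2-yl)phenoxy]-4H-chromen-4-one | COc1ccc2c(=O)cc(-c3ccc(Oc4cc5c(=O)cc(-c6ccc(O)cc6)oc5cc4O)cc3)oc2c1 | intermediate
15 | 5,5''-dideoxyneocryptomerin 7'',4'''-dipivalate | COc1ccc2c(=O)cc(-c3ccc(Oc4cc5c(=O)cc(-c6ccc(OC(=O)C(C)(C)C)cc6)oc5cc4OC(=O)C(C)(C)C)cc3)oc2c1 | intermediate (key-step precursor)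
16 | neocryptomerin 7'',4'''-dipivalate 5,5''-bis(trifluoroacetate) | COc1cc(OC(=O)C(F)(F)F)c2c(=O)cc(-c3ccc(Oc4c(OC(=O)C(F)(F)F)c5c(=O)cc(-c6ccc(OC(=O)C(C)(C)C)cc6)oc5cc4OC(=O)C(C)(C)C)cc3)oc2c1 | intermediate (not isolated)
17 | neocryptomerin 7'',4'''-dipivalate | COc1cc(O)c2c(=O)cc(-c3ccc(Oc4c(O)c5c(=O)cc(-c6ccc(OC(=O)C(C)(C)C)cc6)oc5cc4OC(=O)C(C)(C)C)cc3)oc2c1 | intermediate (key-step product)
18 | neocryptomerin | COc1cc(O)c2c(=O)cc(-c3ccc(Oc4c(O)cc5oc(-c6ccc(O)cc6)cc(=O)c5c4O)cc3)oc2c1 | target

## Step count and least certain steps

Total step count: 10. Longest linear sequence: 10 steps (1 to 18); 4, 6 and 10 enter as purchased partners.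

Step 9 (key step). The most likely failure is that the second metalation, at C5''–H beside the aryloxy group, lags so far behind the first that the reaction stalls after one oxygenation. The extra oxidant and time needed to force it would then allow electrophilic attack of the iodine reagent on the aryloxy-substituted ring B and acidolytic loss of a pivalate followed by phenol oxidation. The fallback oxidises only one C–H bond and brings the other peri oxygen in with a building block.
- It sets out from 9, which is esterified (EDC·HCl, DMAP) with 2',6'-dihydroxy-4'-methoxyacetophenone F1 to the mono-ester 2-acetyl-3-hydroxy-5-methoxyphenyl 4-({7-(benzyloxy)-2-[4-(benzyloxy)phenyl]-4-oxo-4H-chromen-6-yl}oxy)benzoate F2.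
- Acyl shift with LiN(SiMe3)2 (4 equiv) and acid-catalysed closure, where either hydroxyl gives the same ring, should lead to 7''-O,4'''-O-dibenzyl-5''-deoxyneocryptomerin F3.
- Hydrogenolysis gives 5''-deoxyneocryptomerin F4, and forcing acylation (PivCl, DMAP, pyridine, 60 °C) gives 5''-deoxyneocryptomerin 5,7'',4'''-tripivalate F5.
- A single ruthenium-catalysed hydroxylation at C5'', with the whole catalyst and oxidant charge serving one site, gives neocryptomerin 5,7'',4'''-tripivalate F6.
- K2CO3 in methanol then brings the sequence back to the route at 18.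

Step 1. Conversion in the persulfate oxidation is usually incomplete, the hydroquinone product can be oxidised further, and some benzyl ether may be lost during the acid hydrolysis of the sulfate. The fallback forms the ether by metal-catalysed coupling with reversed polarity at the flavone stage.
- It sets out from 1, which is brominated para to the hydroxyl (NBS, MeCN, 0 °C) to 4'-(benzyloxy)-5'-bromo-2'-hydroxyacetophenone F7.
- Condensation with 6 (KOH, EtOH) gives (2E)-1-[4-(benzyloxy)-5-bromo-2-hydroxyphenyl]-3-[4-(benzyloxy)phenyl]prop-2-en-1-one F8.
- I2 in DMSO closes this to 7-(benzyloxy)-2-[4-(benzyloxy)phenyl]-6-bromo-4H-chromen-4-one F9.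
- Copper-catalysed Ullmann-type etherification (CuI, picolinic acid, K3PO4, DMSO, 90 °C) with methyl 4-hydroxybenzoate F10 gives methyl 4-({7-(benzyloxy)-2-[4-(benzyloxy)phenyl]-4-oxo-4H-chromen-6-yl}oxy)benzoate F11.
- LiOH in THF–H2O at room temperature returns the sequence to the route at 9.

Step 2. Addition–elimination on an ester-activated fluoroarene is slow, and at the temperature it needs, air oxidation of the hydroquinone and arylation of the chelated hydroxyl can compete. The fallback uses a far more activated electrophile in another functional-group state.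
- It sets out from 3, which reacts with 4-fluorobenzonitrile F12 (K2CO3, DMF, 70 °C) to give 4-[5-acetyl-2-(benzyloxy)-4-hydroxyphenoxy]benzonitrile F13.
- The nitrile is hydrolysed (KOH, EtOH–H2O, reflux) to the carboxylate, which rejoins the route at 7 in the flask of step 3.

Step 6. The excess amide base may open or add to the pyranone of unit 2 while the acyl shift proceeds on warming, or the ester may simply be cleaved back to 9 and 10. The fallback replaces the rearrangement by a direct C-acylation at low temperature.
- It sets out from 9, which is converted ((COCl)2, cat. DMF, CH2Cl2) into 4-({7-(benzyloxy)-2-[4-(benzyloxy)phenyl]-4-oxo-4H-chromen-6-yl}oxy)benzoyl chloride F14.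
- F14 is added at −78 °C to the dilithium enolate–phenoxide of 10 (LiN(SiMe3)2, THF), which should give the diketone directly and rejoin the route at 12 for the acid-catalysed closure.

## Further compounds

F1 | step 9 | 2',6'-dihydroxy-4'-methoxyacetophenone (purchased partner) | CC(=O)c1c(O)cc(OC)cc1O
F2 | step 9 | 2-acetyl-3-hydroxy-5-methoxyphenyl 4-({7-(benzyloxy)-2-[4-(benzyloxy)phenyl]-4-oxo-4H-chromen-6-yl}oxy)benzoate | CC(=O)c1c(O)cc(OC)cc1OC(=O)c1ccc(Oc2cc3c(=O)cc(-c4ccc(OCc5ccccc5)cc4)oc3cc2OCc2ccccc2)cc1
F3 | step 9 | 7''-O,4'''-O-dibenzyl-5''-deoxyneocryptomerin | COc1cc(O)c2c(=O)cc(-c3ccc(Oc4cc5c(=O)cc(-c6ccc(OCc7ccccc7)cc6)oc5cc4OCc4ccccc4)cc3)oc2c1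
F4 | step 9 | 5''-deoxyneocryptomerin | COc1cc(O)c2c(=O)cc(-c3ccc(Oc4cc5c(=O)cc(-c6ccc(O)cc6)oc5cc4O)cc3)oc2c1
F5 | step 9 | 5''-deoxyneocryptomerin 5,7'',4'''-tripivalate | COc1cc(OC(=O)C(C)(C)C)c2c(=O)cc(-c3ccc(Oc4cc5c(=O)cc(-c6ccc(OC(=O)C(C)(C)C)cc6)oc5cc4OC(=O)C(C)(C)C)cc3)oc2c1
F6 | step 9 | neocryptomerin 5,7'',4'''-tripivalate | COc1cc(OC(=O)C(C)(C)C)c2c(=O)cc(-c3ccc(Oc4c(O)c5c(=O)cc(-c6ccc(OC(=O)C(C)(C)C)cc6)oc5cc4OC(=O)C(C)(C)C)cc3)oc2c1
F7 | step 1 | 4'-(benzyloxy)-5'-bromo-2'-hydroxyacetophenone | CC(=O)c1cc(Br)c(OCc2ccccc2)cc1O
F8 | step 1 | (2E)-1-[4-(benzyloxy)-5-bromo-2-hydroxyphenyl]-3-[4-(benzyloxy)phenyl]prop-2-en-1-one | O=C(/C=C/c1ccc(OCc2ccccc2)cc1)c1cc(Br)c(OCc2ccccc2)cc1O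
F9 | step 1 | 7-(benzyloxy)-2-[4-(benzyloxy)phenyl]-6-bromo-4H-chromen-4-one | O=c1cc(-c2ccc(OCc3ccccc3)cc2)oc2cc(OCc3ccccc3)c(Br)cc12
F10 | step 1 | methyl 4-hydroxybenzoate (purchased partner) | COC(=O)c1ccc(O)cc1
F11 | step 1 | methyl 4-({7-(benzyloxy)-2-[4-(benzyloxy)phenyl]-4-oxo-4H-chromen-6-yl}oxy)benzoate | COC(=O)c1ccc(Oc2cc3c(=O)cc(-c4ccc(OCc5ccccc5)cc4)oc3cc2OCc2ccccc2)cc1
F12 | step 2 | 4-fluorobenzonitrile (purchased partner) | N#Cc1ccc(F)cc1
F13 | step 2 | 4-[5-acetyl-2-(benzyloxy)-4-hydroxyphenoxy]benzonitrile | N#Cc1ccc(Oc2cc(C(C)=O)c(O)cc2OCc2ccccc2)cc1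
F14 | step 6 | 4-({7-(benzyloxy)-2-[4-(benzyloxy)phenyl]-4-oxo-4H-chromen-6-yl}oxy)benzoyl chloride | O=C(Cl)c1ccc(Oc2cc3c(=O)cc(-c4ccc(OCc5ccccc5)cc4)oc3cc2OCc2ccccc2)cc1
A1 | alternative 1 | 4-(4-bromophenoxy)-3-isopropoxycyclobut-2-en-1-one | O=C1C=C(OC(C)C)C1Oc1ccc(Br)cc1
A2 | alternative 1 | (triisopropylsilyloxy)acetylene | C#CO[Si](C(C)C)(C(C)C)C(C)C
A3 | alternative 1 | 2-(4-bromophenoxy)-3-isopropoxy-5-(triisopropylsilyloxy)phenol | CC(C)Oc1cc(O[Si](C(C)C)(C(C)C)C(C)C)cc(O)c1Oc1ccc(Br)cc1
A4 | alternative 2 | 3,5-dimethoxy-2-(trimethylsilyl)phenyl trifluoromethanesulfonate | COc1cc(OC)c([Si](C)(C)C)c(OS(=O)(=O)C(F)(F)F)c1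
A5 | alternative 2 | 3-[4-({5,7-bis(benzyloxy)-2-[4-(benzyloxy)phenyl]-4-oxo-4H-chromen-6-yl}oxy)phenyl]prop-2-ynoic acid | OC(=O)C#Cc1ccc(Oc2c(OCc3ccccc3)cc3oc(-c4ccc(OCc5ccccc5)cc4)cc(=O)c3c2OCc2ccccc2)cc1
A6 | alternative 2 | 5-O-methyl-5'',7'',4'''-tri-O-benzylneocryptomerin | COc1cc(OC)c2c(=O)cc(-c3ccc(Oc4c(OCc5ccccc5)cc5oc(-c6ccc(OCc7ccccc7)cc6)cc(=O)c5c4OCc4ccccc4)cc3)oc2c1
A7 | alternative 3 | methyl 4-(6-isopropoxy-2-methoxy-3-{3-[4-(isopropoxy)phenyl]-3-oxopropanoyl}phenoxy)benzoate | COC(=O)c1ccc(Oc2c(OC(C)C)ccc(C(=O)CC(=O)c3ccc(OC(C)C)cc3)c2OC)cc1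
A8 | alternative 3 | methyl 4-({7-isopropoxy-2-[4-(isopropoxy)phenyl]-5-methoxy-4-oxo-4H-chromen-6-yl}oxy)benzoate | COC(=O)c1ccc(Oc2c(OC(C)C)cc3oc(-c4ccc(OC(C)C)cc4)cc(=O)c3c2OC)cc1
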